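**Retrosynthetic overview**

1. Target 25 ⇐ selective O‑acetylation of diol lactone 24 ⇐ anti‑aldol of lactol 20 with ethyl glyoxylate, reduction and γ‑lactonisation (the hydroxy‑lactone ring is formed last).
2. 20 ⇐ lactone 19 ⇐ rhodium‑catalysed asymmetric conjugate addition of alkenylboronate 17 to furan‑2(5H)‑one (sets the side‑chain CH).
3. 17 ⇐ methyl ketone 14 ⇐ key step: semipinacol ring contraction of trans‑decalin chlorohydrin 12 (six‑membered ring B becomes the cyclopentane and the hydrindane C‑1 centre is set).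
4. 12 ⇐ catalytic enantioselective proton‑initiated bicyclisation of chlorotriene 11 (ring A, then ring B, in one operation).
5. 11 ⇐ Negishi coupling of alkenyl iodide 5 with the alkylzinc from iodide 9, both made by zirconium‑catalysed carboalumination of alkynes 3 and 6.

Assumption: where a stereocentre is destroyed later (C‑2 of 12, the lactol carbon of 20 and 22), one epimer or the mixture is drawn; this does not affect the route.

**Route**

Step 1
Reactants: 1 5-bromo-2-methylpent-2-ene; 2 lithium acetylide ethylenediamine complex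
Product: 3 6-methylhept-5-en-1-yne
Conditions: DMSO, 10 °C to rt
Reagents that add atoms: none
Why: SN2 alkylation of the acetylide by the primary bromide (acetylide alkylation), with no stereocentre formed.

Step 2
Reactants: 3 6-methylhept-5-en-1-yne
Product: 5 (1E)-1-iodo-2,6-dimethylhepta-1,5-diene, via alkenylalane 4 (not isolated)
Conditions: AlMe3 (2 equiv), Cp2ZrCl2 (0.2 equiv), CH2Cl2, rt; then I2, THF, −30 °C
Reagents that add atoms: trimethylaluminium C[Al](C)C; iodine II
Why: Negishi zirconium‑catalysed carboalumination adds methyl and aluminium syn across the terminal alkyne (methyl to the internal carbon) and iodinolysis of the C–Al bond goes with retention, which fixes the (E)-trisubstituted alkene.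

Step 3
Reactants: 6 but-3-yn-1-ol
Product: 8 (3E)-4-chloro-3-methylbut-3-en-1-ol, via alanyl alkoxide 7 (not isolated)
Conditions: AlMe3 (3 equiv), Cp2ZrCl2 (0.25 equiv), CH2Cl2, 0 °C to rt; then N-chlorosuccinimide, THF, −30 °C; aqueous work-up
Reagents that add atoms: trimethylaluminium C[Al](C)C; N-chlorosuccinimide O=C1CCC(=O)N1Cl
Why: The same Negishi carboalumination on the aluminium alkoxide of 6, followed by chlorinolysis of the alkenyl–aluminium bond with retention, gives the (E)-chloroalkene whose geometry later becomes the equatorial C–Cl bond.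

Step 4
Reactants: 8 (3E)-4-chloro-3-methylbut-3-en-1-ol
Product: 9 (1E)-1-chloro-4-iodo-2-methylbut-1-ene
Conditions: I2, PPh3, imidazole, CH2Cl2, 0 °C
Reagents that add atoms: iodine II
Why: Appel‑type iodination of the primary alcohol, with the vinyl chloride inert.

Step 5
Reactants: 9 (1E)-1-chloro-4-iodo-2-methylbut-1-ene; 5 (1E)-1-iodo-2,6-dimethylhepta-1,5-diene
Product: 11 (1E,5E)-1-chloro-2,6,10-trimethylundeca-1,5,9-triene, via alkylzinc iodide 10 (not isolated)
Conditions: Zn dust, LiCl, THF, 40 °C; then 5, Pd(PPh3)4 (3 mol%), THF, rt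
Reagents that add atoms: none
Why: Zinc insertion into the primary C–I bond and Negishi sp3–sp2 cross‑coupling with retention of the alkenyl iodide geometry, the vinyl chloride being unreactive towards Pd(PPh3)4 at room temperature.

Step 6
Reactants: 11 (1E,5E)-1-chloro-2,6,10-trimethylundeca-1,5,9-triene
Product: 12 (1R,2R,4aS,8aS)-1-chloro-2,5,5,8a-tetramethyldecahydronaphthalen-2-ol
Conditions: (S,S)-IDPi (chiral imidodiphosphorimidate Brønsted acid, 5 mol%), H2O (3 equiv), (CF3)3COH/CH2Cl2, −40 °C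
Reagents that add atoms: water O
Why: Proposed new method: the confined chiral acid protonates the terminal isopropylidene group on one enantioface and the cation is relayed through an all‑chair anti (Stork–Eschenmoser) bicyclisation in which the (5E)-alkene gives the trans ring fusion, the (1E)-chloroalkene is attacked at its CHCl carbon (Markovnikov, six‑membered ring) so that chlorine ends equatorial, and the tertiary cation is captured anti by water, the closest known reactions being the IDPi‑catalysed asymmetric polyene cyclisation of homofarnesol and Lansbury‑type chloro‑olefin‑terminated cationic cyclisations.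

Step 7
Reactants: 12 (1R,2R,4aS,8aS)-1-chloro-2,5,5,8a-tetramethyldecahydronaphthalen-2-ol
Product: 14 1-[(1S,3aS,7aS)-4,4,7a-trimethyloctahydro-1H-inden-1-yl]ethan-1-one, via magnesium alkoxide 13 (not isolated)
Conditions: EtMgBr (1.1 equiv), THF, 0 °C; then toluene, 80 °C
Reagents that add atoms: none
Why: Semipinacol (Tiffeneau‑type halohydrin) ring contraction in which the equatorial C‑1–Cl bond is antiperiplanar to the C‑2–C‑3 ring bond, so that this bond migrates with inversion at C‑1 while C‑2 becomes the acetyl carbonyl, turning ring B into the cyclopentane with the acetyl group cis to the angular methyl; epoxide formation and E2 elimination are geometrically impossible and either C‑2 epimer converges.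

Step 8
Reactants: 14 1-[(1S,3aS,7aS)-4,4,7a-trimethyloctahydro-1H-inden-1-yl]ethan-1-one
Product: 16 1-[(1S,3aS,7aS)-4,4,7a-trimethyloctahydro-1H-inden-1-yl]ethenyl trifluoromethanesulfonate, via potassium enolate 15 (not isolated)
Conditions: KN(SiMe3)2, THF, −78 °C; then PhNTf2, −78 °C to 0 °C
Reagents that add atoms: N-phenylbis(trifluoromethanesulfonimide) O=S(=O)(N(c1ccccc1)S(=O)(=O)C(F)(F)F)C(F)(F)F
Why: Kinetic deprotonation at the methyl group (the ring CH is tertiary and hindered) and O‑triflation give the terminal enol triflate without touching the C‑1 stereocentre.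

Step 9
Reactants: 16 1-[(1S,3aS,7aS)-4,4,7a-trimethyloctahydro-1H-inden-1-yl]ethenyl trifluoromethanesulfonate
Product: 17 4,4,5,5-tetramethyl-2-{1-[(1R,3aS,7aR)-4,4,7a-trimethyloctahydro-1H-inden-1-yl]ethenyl}-1,3,2-dioxaborolane
Conditions: B2pin2, PdCl2(PPh3)2 (3 mol%), PPh3, KOPh, toluene, 50 °C
Reagents that add atoms: bis(pinacolato)diboron CC1(C)OB(OC1(C)C)B1OC(C)(C)C(C)(C)O1
Why: Miyaura borylation of an alkenyl triflate, which leaves all stereocentres untouched (the descriptor change is only a priority change).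

Step 10
Reactants: 17 4,4,5,5-tetramethyl-2-{1-[(1R,3aS,7aR)-4,4,7a-trimethyloctahydro-1H-inden-1-yl]ethenyl}-1,3,2-dioxaborolane; 18 furan-2(5H)-one
Product: 19 (4R)-4-{1-[(1R,3aS,7aS)-4,4,7a-trimethyloctahydro-1H-inden-1-yl]ethenyl}oxolan-2-one
Conditions: [Rh(cod)OH]2 (2.5 mol%), (R)-BINAP (6 mol%), K3PO4 (0.5 equiv), dioxane/H2O (10:1), 60 °C; acidic work-up
Reagents that add atoms: none
Why: Hayashi–Miyaura rhodium‑catalysed asymmetric 1,4‑addition, in which the (R)-BINAP–rhodium alkenyl species adds to one enantioface of the butenolide and sets the (4R) centre by catalyst control.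

Step 11
Reactants: 19 (4R)-4-{1-[(1R,3aS,7aS)-4,4,7a-trimethyloctahydro-1H-inden-1-yl]ethenyl}oxolan-2-one
Product: 20 (4R)-4-{1-[(1R,3aS,7aS)-4,4,7a-trimethyloctahydro-1H-inden-1-yl]ethenyl}oxolan-2-ol (mixture of anomers)
Conditions: i-Bu2AlH (1.1 equiv), CH2Cl2, −78 °C
Reagents that add atoms: none
Why: Partial reduction of the lactone to the lactol via the stable tetrahedral aluminate at low temperature, with the alkene and the existing stereocentres unaffected.

Step 12
Reactants: 20 (4R)-4-{1-[(1R,3aS,7aS)-4,4,7a-trimethyloctahydro-1H-inden-1-yl]ethenyl}oxolan-2-ol; 21 ethyl glyoxylate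
Product: 24 (3R,4R)-3-hydroxy-4-{(2R)-1-hydroxy-3-[(1R,3aS,7aS)-4,4,7a-trimethyloctahydro-1H-inden-1-yl]but-3-en-2-yl}oxolan-2-one, via aldol lactol 22 (not isolated), via triol ester 23 (not isolated)
Conditions: 21 (polymeric form, toluene solution), (S)-α,α-bis[3,5-bis(trifluoromethyl)phenyl]pyrrolidin-2-ylmethanol (10 mol%), MeCN/H2O, rt; then NaBH4, EtOH, 0 °C; then p-TsOH·H2O (cat.), CH2Cl2, rt
Reagents that add atoms: none
Why: Enamine‑mediated direct cross‑aldol (Hayashi diarylprolinol conditions) of the latent hydroxy aldehyde with the non‑enolisable glyoxylate gives the anti adduct with catalyst control at both new centres, NaBH4 reduces the lactol to the diol, and acid closes the favoured five‑membered lactone, in which the anti aldol relationship appears as the cis hydroxy/alkyl arrangement.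

Step 13
Reactants: 24 (3R,4R)-3-hydroxy-4-{(2R)-1-hydroxy-3-[(1R,3aS,7aS)-4,4,7a-trimethyloctahydro-1H-inden-1-yl]but-3-en-2-yl}oxolan-2-one
Product: 25 (2R)-2-[(3R,4R)-4-hydroxy-5-oxooxolan-3-yl]-3-[(1R,3aS,7aS)-4,4,7a-trimethyloctahydro-1H-inden-1-yl]but-3-en-1-yl acetate
Conditions: AcCl (1.05 equiv), 2,4,6-collidine, CH2Cl2, −78 °C
Reagents that add atoms: acetyl chloride CC(Cl)=O
Why: Kinetically selective acetylation of the primary alcohol over the hindered and less nucleophilic α‑hydroxy‑lactone hydroxyl.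

**Compound list**

1 | 5-bromo-2-methylpent-2-ene | CC(C)=CCCBr | starting material
2 | lithium acetylide ethylenediamine complex | [Li]C#C.NCCN | starting material
3 | 6-methylhept-5-en-1-yne | C#CCCC=C(C)C | intermediate
4 | [(1E)-2,6-dimethylhepta-1,5-dien-1-yl]dimethylalumane | C[Al](C)/C=C(\C)CCC=C(C)C | intermediate
5 | (1E)-1-iodo-2,6-dimethylhepta-1,5-diene | I/C=C(\C)CCC=C(C)C | intermediate
6 | but-3-yn-1-ol | C#CCCO | starting material
7 | {[(3E)-4-(dimethylalumanyl)-3-methylbut-3-en-1-yl]oxy}dimethylalumane | C[Al](C)/C=C(\C)CCO[Al](C)C | intermediate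
8 | (3E)-4-chloro-3-methylbut-3-en-1-ol | Cl/C=C(\C)CCO | intermediate
9 | (1E)-1-chloro-4-iodo-2-methylbut-1-ene | Cl/C=C(\C)CCI | intermediate
10 | [(3E)-4-chloro-3-methylbut-3-en-1-yl]zinc iodide | Cl/C=C(\C)CC[Zn]I | intermediate
11 | (1E,5E)-1-chloro-2,6,10-trimethylundeca-1,5,9-triene | Cl/C=C(\C)CC/C=C(\C)CCC=C(C)C | intermediate
12 | (1R,2R,4aS,8aS)-1-chloro-2,5,5,8a-tetramethyldecahydronaphthalen-2-ol (trans-decalin, equatorial Cl) | Cl[C@H]1[C@](C)(O)CC[C@H]2C(C)(C)CCC[C@]12C | intermediate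
13 | bromomagnesium (1R,2R,4aS,8aS)-1-chloro-2,5,5,8a-tetramethyldecahydronaphthalen-2-olate | Cl[C@H]1[C@](C)(O[Mg]Br)CC[C@H]2C(C)(C)CCC[C@]12C | intermediate
14 | 1-[(1S,3aS,7aS)-4,4,7a-trimethyloctahydro-1H-inden-1-yl]ethan-1-one (trans-hydrindane, acetyl cis to angular methyl) | CC(=O)[C@H]1CC[C@H]2C(C)(C)CCC[C@]12C | intermediate
15 | potassium 1-[(1S,3aS,7aS)-4,4,7a-trimethyloctahydro-1H-inden-1-yl]ethen-1-olate | C=C(O[K])[C@H]1CC[C@H]2C(C)(C)CCC[C@]12C | intermediate
16 | 1-[(1S,3aS,7aS)-4,4,7a-trimethyloctahydro-1H-inden-1-yl]ethenyl trifluoromethanesulfonate | C=C(OS(=O)(=O)C(F)(F)F)[C@H]1CC[C@H]2C(C)(C)CCC[C@]12C | intermediate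
17 | 4,4,5,5-tetramethyl-2-{1-[(1R,3aS,7aR)-4,4,7a-trimethyloctahydro-1H-inden-1-yl]ethenyl}-1,3,2-dioxaborolane | C=C(B1OC(C)(C)C(C)(C)O1)[C@H]1CC[C@H]2C(C)(C)CCC[C@]12C | intermediate
18 | furan-2(5H)-one | O=C1OCC=C1 | starting material
19 | (4R)-4-{1-[(1R,3aS,7aS)-4,4,7a-trimethyloctahydro-1H-inden-1-yl]ethenyl}oxolan-2-one | C=C([C@H]1CC[C@H]2C(C)(C)CCC[C@]12C)[C@@H]1COC(=O)C1 | intermediate
20 | (4R)-4-{1-[(1R,3aS,7aS)-4,4,7a-trimethyloctahydro-1H-inden-1-yl]ethenyl}oxolan-2-ol (anomers) | C=C([C@H]1CC[C@H]2C(C)(C)CCC[C@]12C)[C@@H]1COC(O)C1 | intermediate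
21 | ethyl glyoxylate (ethyl oxoacetate) | CCOC(=O)C=O | starting material
22 | ethyl (2R)-2-hydroxy-2-[(3S,4R)-2-hydroxy-4-{1-[(1R,3aS,7aS)-4,4,7a-trimethyloctahydro-1H-inden-1-yl]ethenyl}oxolan-3-yl]acetate (anomers) | C=C([C@H]1CC[C@H]2C(C)(C)CCC[C@]12C)[C@@H]1COC(O)[C@@H]1[C@@H](O)C(=O)OCC | intermediate
23 | ethyl (2R,3R,4R)-2-hydroxy-3,4-bis(hydroxymethyl)-5-[(1R,3aS,7aS)-4,4,7a-trimethyloctahydro-1H-inden-1-yl]hex-5-enoate | C=C([C@H]1CC[C@H]2C(C)(C)CCC[C@]12C)[C@H](CO)[C@H](CO)[C@@H](O)C(=O)OCC | intermediate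
24 | (3R,4R)-3-hydroxy-4-{(2R)-1-hydroxy-3-[(1R,3aS,7aS)-4,4,7a-trimethyloctahydro-1H-inden-1-yl]but-3-en-2-yl}oxolan-2-one | C=C([C@H]1CC[C@H]2C(C)(C)CCC[C@]12C)[C@H](CO)[C@@H]1COC(=O)[C@@H]1O | intermediate
25 | (2R)-2-[(3R,4R)-4-hydroxy-5-oxooxolan-3-yl]-3-[(1R,3aS,7aS)-4,4,7a-trimethyloctahydro-1H-inden-1-yl]but-3-en-1-yl acetate | C=C([C@H]1CC[C@H]2C(C)(C)CCC[C@]12C)[C@H](COC(C)=O)[C@@H]1COC(=O)[C@@H]1O | target

**Step count and risks**

Total: 13 steps. Longest linear sequence: 11 steps (steps 1, 2, 5 to 13); steps 3 and 4 form the short branch.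

Most likely to fail:

1. Step 6 (the proposed new bicyclisation). The weakly nucleophilic chloroalkene may terminate poorly, the tertiary cation may eliminate instead of being hydrated, and enantiocontrol on an all‑hydrocarbon triene is unproven. Fallback by known chemistry, setting out from 5 and returning at 14: 5 is coupled (Pd(PPh3)4, THF) with pent-3-yn-1-ylzinc iodide F1 (from 5-iodopent-2-yne, Zn dust and LiCl) to give (6E)-7,11-dimethyldodeca-6,10-dien-2-yne F2. Johnson's alkyne‑terminated cationic bicyclisation (CF3CO2H, CH2Cl2, −78 °C) gives the enol trifluoroacetate F3. Hydrolysis (K2CO3, MeOH/H2O, which also equilibrates the acetyl group cis to the angular methyl) gives the racemic ketone, that is 14 together with its enantiomer F4. Preparative HPLC on a chiral stationary phase removes F4 and the route continues from 14 at step 8. This fallback reaches 14 directly and bypasses the chlorohydrin ring contraction (steps 3 to 7).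

2. Step 10 (rhodium‑catalysed conjugate addition). The α‑branched, hindered alkenylboronate may transmetalate slowly or protodeboronate. Fallback setting out from 17 and returning at 19: Suzuki coupling of 17 with 4-bromofuran-2(5H)-one (Pd(PPh3)4, K2CO3, dioxane/H2O, 60 °C) gives the dienyl butenolide 4-{1-[(1S,3aS,7aS)-4,4,7a-trimethyloctahydro-1H-inden-1-yl]ethenyl}furan-2(5H)-one F5. Buchwald‑type copper hydride asymmetric conjugate reduction (Cu(OAc)2, the p-tol-BINAP enantiomer that gives the (4R) centre, polymethylhydrosiloxane, t-BuOH, toluene) then gives 19.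

3. Step 12 (organocatalytic aldol, reduction, lactonisation). Facial and anti/syn control with a β‑branched lactol donor, and five‑ versus six‑membered lactonisation, are uncertain. Fallback with auxiliary control, setting out from 19 and returning at 24: 19 is opened and silylated (KOH, THF/H2O; t-BuMe2SiCl, imidazole, DMF; K2CO3, MeOH/H2O) to the silyloxy acid F6. Coupling (t-BuCOCl, Et3N, LiCl, THF) with (4R)-4-benzyl-1,3-oxazolidin-2-one gives the N-acyl oxazolidinone F7. The Evans magnesium‑halide‑catalysed anti‑aldol with ethyl glyoxylate (MgCl2, Et3N, Me3SiCl, EtOAc; then CF3CO2H, MeOH) gives the anti‑aldol imide F8. NaBH4 (THF/H2O) removes the auxiliary to give the hydroxy ester F9, which lactonises on mild acid treatment to the silyl‑protected hydroxy lactone F10. Bu4NF (THF) then gives 24.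

Further compounds
F1 | step 6 | pent-3-yn-1-ylzinc iodide | CC#CCC[Zn]I
F2 | step 6 | (6E)-7,11-dimethyldodeca-6,10-dien-2-yne | CC#CCC/C=C(\C)CCC=C(C)C
F3 | step 6 | racemic 1-[(3aS,7aS)-4,4,7a-trimethyloctahydro-1H-inden-1-ylidene]ethyl trifluoroacetate (one enantiomer drawn, alkene geometry mixed) | CC(OC(=O)C(F)(F)F)=C1CC[C@H]2C(C)(C)CCC[C@]12C
F4 | step 6 | 1-[(1R,3aR,7aR)-4,4,7a-trimethyloctahydro-1H-inden-1-yl]ethan-1-one (enantiomer of 14) | CC(=O)[C@@H]1CC[C@@H]2C(C)(C)CCC[C@@]12C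
F5 | step 10 | 4-{1-[(1S,3aS,7aS)-4,4,7a-trimethyloctahydro-1H-inden-1-yl]ethenyl}furan-2(5H)-one | C=C([C@H]1CC[C@H]2C(C)(C)CCC[C@]12C)C1=CC(=O)OC1
F6 | step 12 | (3R)-3-({[tert-butyl(dimethyl)silyl]oxy}methyl)-4-[(1R,3aS,7aS)-4,4,7a-trimethyloctahydro-1H-inden-1-yl]pent-4-enoic acid | C=C([C@H]1CC[C@H]2C(C)(C)CCC[C@]12C)[C@H](CO[Si](C)(C)C(C)(C)C)CC(O)=O
F7 | step 12 | (4R)-4-benzyl-3-{(3R)-3-({[tert-butyl(dimethyl)silyl]oxy}methyl)-4-[(1R,3aS,7aS)-4,4,7a-trimethyloctahydro-1H-inden-1-yl]pent-4-enoyl}-1,3-oxazolidin-2-one | C=C([C@H]1CC[C@H]2C(C)(C)CCC[C@]12C)[C@H](CO[Si](C)(C)C(C)(C)C)CC(=O)N1[C@H](Cc2ccccc2)COC1=O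
F8 | step 12 | ethyl (2R,3S,4R)-3-{[(4R)-4-benzyl-2-oxo-1,3-oxazolidin-3-yl]carbonyl}-4-({[tert-butyl(dimethyl)silyl]oxy}methyl)-2-hydroxy-5-[(1R,3aS,7aS)-4,4,7a-trimethyloctahydro-1H-inden-1-yl]hex-5-enoate | C=C([C@H]1CC[C@H]2C(C)(C)CCC[C@]12C)[C@H](CO[Si](C)(C)C(C)(C)C)[C@H](C(=O)N1[C@H](Cc2ccccc2)COC1=O)[C@@H](O)C(=O)OCC
F9 | step 12 | ethyl (2R,3R,4R)-4-({[tert-butyl(dimethyl)silyl]oxy}methyl)-2-hydroxy-3-(hydroxymethyl)-5-[(1R,3aS,7aS)-4,4,7a-trimethyloctahydro-1H-inden-1-yl]hex-5-enoate | C=C([C@H]1CC[C@H]2C(C)(C)CCC[C@]12C)[C@H](CO[Si](C)(C)C(C)(C)C)[C@H](CO)[C@@H](O)C(=O)OCC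
F10 | step 12 | (3R,4R)-4-{(2R)-1-{[tert-butyl(dimethyl)silyl]oxy}-3-[(1R,3aS,7aS)-4,4,7a-trimethyloctahydro-1H-inden-1-yl]but-3-en-2-yl}-3-hydroxyoxolan-2-one | C=C([C@H]1CC[C@H]2C(C)(C)CCC[C@]12C)[C@H](CO[Si](C)(C)C(C)(C)C)[C@@H]1COC(=O)[C@@H]1O
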